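What is left of the starting complex after the protic impurity has taken its share is what I reckon with. The impurity is charged at 5.00% of the complex, so with one complex lost per impurity, a fraction s = 95.0% stays available for exchange.

all flasks: starting complex 10 mM

| charge | incoming ligand | leaving ligand | protic impurity | capture agent | remark | time |
|---|---|---|---|---|---|---|
| Thursday's | 29 mM | 5 mM | 0.50 mM | 1 mM | run made earlier |  |
| Friday's | 46 mM | 5 mM | 0.50 mM | 1 mM | run made earlier |  |
| alder | 20.0 mM | 5.00 mM | 0.500 mM | 1.00 mM |  | 12 h |
| maple | 30.0 mM | 5.00 mM | 0.500 mM | 1.00 mM |  | 12 h |
| larch | 40.0 mM | 5.00 mM | 0.500 mM | 1.00 mM |  | 12 h |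

| run | time / h | complex with two exchanged / % |
|---|---|---|
| Thursday's | 1.00 | 0 |
| Thursday's | 2.00 | 0.2 |
| Thursday's | 5.00 | 0 |
| Thursday's | 12.0 | 4.8 |
| Friday's | 1.00 | 1.2 |
| Friday's | 2.00 | 2.8 |
| Friday's | 5.00 | 3.2 |
| Friday's | 12.0 | 12.0 |

(standard deviation of a reading: 1 percentage point)

1. final complex with two exchanged, as a percentage of the starting complex charged, for each flask in turn (alder, maple, larch)

- steps thought possible: starting complex + incoming ligand -> leaving ligand + complex with one exchanged; complex with one exchanged + incoming ligand -> leaving ligand + complex with two exchanged; complex with two exchanged + incoming ligand -> leaving ligand + complex with three exchanged; protic impurity + starting complex -> quenched substrate; complex with one exchanged + capture agent -> trapped intermediate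

My ladder runs from fast to slow. On the first rung I assume the quench is over before exchange gets going, so I simply start from s. On the next rung I hold the incoming ligand constant, which makes both exchanges pseudo-first-order, and give them one shared rate constant k. Integrating the two steps in closed form, with the exchange dose u = k × ligand × time, gives the twice-exchanged fraction f = s[1 − (1 + u)exp(−u)].

Friday's reading of 12.0% at 12.0 h solves to u = 0.613, so k = 1.11 M⁻¹ h⁻¹, the exchange constant, a reading with that reading's scatter. For Thursday's run it gives 5.50% against the 4.8% read, and a reading scatters by 1 percentage point.

At the asked time the doses are 0.266, 0.400 and 0.533 in alder, maple and larch. The top rung is the exchange time, the inverse of k × ligand, which comes to 45.1 h, 30.0 h and 22.5 h in the same order. The asked 12 h is shorter than each of these, so by my reckoning these flasks stand on the early, rising part of the curve. The doses give me 2.83%, 5.84% and 9.53%.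

The forecast says 2%, 5.1% and 9.1%, since “the yield scales about as L²”; my figures stand higher at each flask.

The flasks give 3.01%, 6.13% and 9.88% in alder, maple and larch, and the forecast stands within its margin at each.

    starting complex + incoming ligand → leaving ligand + complex with one exchanged (k = 1.50 M⁻¹ h⁻¹)
    complex with one exchanged + incoming ligand → leaving ligand + complex with two exchanged (k = 1.10 M⁻¹ h⁻¹)
    complex with two exchanged + incoming ligand → leaving ligand + complex with three exchanged (k = 0.240 M⁻¹ h⁻¹)
    protic impurity + starting complex → quenched substrate (k = 230 M⁻¹ h⁻¹)
    complex with one exchanged + capture agent → trapped intermediate (k = 10.0 M⁻¹ h⁻¹)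

In alder, at dose 0.266, my rule gave 2.83% against 3.01%. At 12.0 h alder's complex with one exchanged is still made 2.85 times faster than it is used up, each step taken net, and the second exchange had 5.5% of its turnover behind it at 2.40 h. In larch, at dose 0.533, my rule gave 9.53% against 9.88%, with 48.8% of the starting complex still standing at 12.0 h.

The earlier runs and the new flask are calculated on assumed constants; the scatter is artificial.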